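## Structural features

The target is a halimane-type diterpenoid methyl ester (halimane numbering throughout). A cyclohexene (ring A, C1–C5 and C10) is fused through the C5–C10 bond to a cyclohexane (ring B, C5–C10), and the only ring unsaturation is the trisubstituted C1=C10 double bond. Ring A carries the quaternary C4 (S; methyl and CO2Me) directly next to the ring-fusion methine C5 (R). Beyond sp2 C10, ring B carries the quaternary C9 (S; methyl and the C11–C15 chain) next to C8 (R; methyl), and the two methyl groups are cis. The chain ends in a trisubstituted 2,3-epoxy alcohol (C13 R, C14 R, C15–OH) that is too far from the ring stereocentres to be controlled by them. Fragile groups are the epoxy alcohol (acid opening, Payne rearrangement in base) and the C1=C10 alkene (acid can move it to the tetrasubstituted C5=C10 position); the neopentyl-like ester is slow in acyl substitution. The real difficulty is the C4–C5 bond between a quaternary and a tertiary carbon, with both configurations fixed and the alkene held at C1–C10. The key step exploits the fact that C4 is α to the carboxyl carbon and C5 is allylic to C1=C10, while C2–C3 bridges C1 and C4: the array O=C–C4–C5–C10=C1 is the retron of a lactone enolate Claisen shift.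

## Logic of the disconnections

25 to 24: the two C–O bonds of the oxirane (C13–O, C14–O) are cut. A 2,3-epoxy alcohol is the retron of a titanium–tartrate epoxidation of an E allylic alcohol, and the fragile group then enters last. Two remote stereocentres disappear. The forward step must be reagent-controlled and must leave C1=C10 alone.

24 to 22: the C13–CH3 and C14–C15 bonds are cut. A trisubstituted alkene with methyl cis to CH2OH is what syn methylmetalation of a terminal alkyne followed by a one-carbon electrophile delivers. The chain shrinks to a butynyl group and the alkene geometry needs no separate control. The organoaluminium reagent must spare the hindered ester.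

22 to 20: the ester O–CH3 bond is cut and a silyl group is put back on C14. The acid is what the sigmatropic step releases, and the silyl group masks the acidic alkyne C–H in all enolate steps. The forward esterification must be an O-alkylation, since acyl substitution at the C4 carbonyl is slow.

20 to 17 (key): the C4–C5 bond is cut and the carboxyl oxygen is reconnected to C1. Ring A, the quaternary C4, the tertiary C5 and the alkene position are exchanged for one carbinol centre at C1 in a δ-lactone. The forward step demands the (1R) configuration, O-silylation of the enolate, and a [3,3] shift through the boat that the C2–C3 bridge enforces.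

17 to 15: the lactone C(=O)–O bond and the C1–H bond are cut. A ketone at C1 flanked by a bulky alkenyl group and a CH2 chain is a good substrate for reagent-controlled reduction. No stereocentre is left at C1. The reducing system must add 1,2 and override any bias from C8 and C9.

15 to 13 and 3: the C1–C10 bond is cut. Ring B (as an alkenyl electrophile) is joined to a C1–C4 chain that already carries the methyl and the ester. The coupling must select the aldehyde over the ester and must tolerate a triflate next to a quaternary carbon; its adduct 14 is oxidised, so its C1 configuration is irrelevant.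

13 to 10: the enol O–S bond and the C14–Si bond are cut. C9 is quaternary, so the ketone enolises only toward C5 and the triflate regiochemistry is unambiguous. The alkyne must be silylated before the strong base is used.

10 to 7 to 6: the C10–C14 bond is reconnected and the C10=C14 enone restored. A ketone with a terminal alkyne on a two-carbon tether is the retron of an epoxy ketone fragmentation. The chain and ring B thus come from one bicyclic enone that already holds C8 and C9. The epoxide configuration is irrelevant.

6 to 4: the C8–CH3 bond is traced back to the saturated ketone of 4 (methylenation, then hydrogen). 4 is available as one enantiomer with C9 in place. The olefination must select the saturated ketone, and hydrogen must add to the exocyclic alkene only, anti to the angular methyl.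

3 to 1: the ester bond is traced to ring-opening of 1 and C1 is raised to the aldehyde level. The lactone contains the whole C1–C4 chain with its methyl branch.

## Other disconnections considered

Alternative 1: The cut goes through C5–C10 and C8–C9. The forward step would be an intramolecular Diels–Alder reaction of the open-chain ester A1, in which the (5E,7Z)-diene C5–C8 adds across the remote C9=C10 bond of the allene (heat, or Ni(cod)2 with tris(2-biphenylyl) phosphite), giving A2 with a C6=C7 double bond and C13 masked as a dioxolane.
- In its favour: both rings, three stereocentres (C5, C8, C9) and the C1=C10 alkene would arise in one operation. The alkene position is fixed by the allene as firmly as by the sigmatropic shift, which makes the two plans equal on that point. On ring construction per step this alternative is the better one.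
- Against it: the diene terminus C8 must be Z with an inside methyl, which disfavours the s-cis conformer and invites 1,5-hydrogen shifts. C9 can only be set if the trisubstituted allene is one axial enantiomer. The quaternary C4 must be built beforehand on an acyclic compound and must direct the diene face although methyl and ester differ little in size.
- Afterwards C6=C7 would have to be hydrogenated beside C1=C10, and the C13 ketone converted into the E allylic alcohol by olefination of a methyl ketone (E/Z question) and a reduction next to the C4 ester.
- Comparison: three independent stereo-elements (C4, the allene axis, the diene geometry) would have to cooperate, whereas the chosen plan derives C4, C5 and the alkene from one carbinol centre. The core is shorter; the total including precursor and side chain probably is not.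

Alternative 2: The cut removes C4–C5 and C2–C3. The forward step would be an intermolecular Diels–Alder reaction of the ring B diene A3 (C5=C10 and C1=C2, allyl on C9) with methyl methacrylate A4 under EtAlCl2, giving A5 with the alkene at C1=C10.
- In its favour: it makes the same critical C4–C5 bond and places the alkene equally well. Both partners are simple, and the ester arrives as the methyl ester. The step count to the bicyclic core is clearly lower, so on step economy this alternative is the better one.
- Against it: the bond must form without a tether between ring carbon C5 and the fully substituted carbon of the dienophile. The C6 substituent on the diene terminus favours the needed orientation, while the C9 substituent on C10 opposes it. Endo/exo selection between methyl and ester on one carbon, which decides C4, is usually weak for methacrylates. The diene faces differ only by methyl against CH2 on C9, and the Lewis acid may isomerise or oligomerise the diene.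
- The allyl group would also need hydroboration, oxidation and homologation before the C13–C15 end could be built.
- Comparison: three selectivities (regio, endo/exo, facial) would rest on small steric differences, where the chosen plan settles them by the bridge of the boat and by C1.

Alternative 3: The cut removes the C8–methyl bond and C9–C11. The forward step would be a copper-catalysed conjugate addition of AlMe3 to 2-methylcyclohex-2-enone A6 (copper thiophene-2-carboxylate, chiral phosphoramidite), followed by allylation of the aluminium enolate with allyl iodide A7 anti to the new methyl, giving A8 with C8 and C9 set.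
- In its favour: two adjacent stereocentres would come from achiral materials in one catalytic operation, with no chiral-pool compound and no hydrogenation-face question. As an entry to a stereodefined ring B ketone it is shorter than steps 2–5 and at least their equal.
- Against it: no ring closes and the C4–C5 problem is untouched, so it competes with the front end of the route and not with its key step. Its selectivities would depend on the ligand and on allylation of a hindered enolate. The allyl group is one carbon short of the butynyl chain, and extension with the ketone masked would return the steps that were saved.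
- Comparison: on structure it is complementary (A8 could enter the same lactone chemistry). On mechanism, catalyst control replaces the substrate control of steps 2–3. Overall step counts should be about equal.

Key step: step 11

Remark on the chemistry: 3 is racemic, so 14–17 are carried as epimer mixtures at the carbon α to the ester (C4) and are drawn without a descriptor there; both epimers give the same enolate in step 11. The (1R) descriptor of 17 and the (4S,5R) descriptors of 20 were checked against the boat geometry and against 25 and need no change.

Step 1
Reactants: 1 3-methyloxan-2-one (racemic)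
Product: 3 methyl 2-methyl-5-oxopentanoate (racemic), via hydroxy ester 2 (not isolated)
Conditions: MeOH, H2SO4 (cat.), reflux; NaHCO3, concentrate cold; then PhI(OAc)2, TEMPO (cat.), CH2Cl2, rt
Reagents that add atoms: methanol CO
Why: Acid-catalysed methanolysis opens the δ-lactone, and the hydroxy ester is oxidised at once (TEMPO/PhI(OAc)2 alcohol oxidation) before it can close again. The α-centre is left racemic on purpose because it is erased in step 11.

Step 2
Reactants: 4 (R)-Wieland–Miescher ketone
Product: 5 (4aS)-4a-methyl-5-methylidene-4,4a,5,6,7,8-hexahydronaphthalen-2(3H)-one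
Conditions: Ph3PCH3Br, KOtBu, THF, 0 °C → rt
Reagents that add atoms: methyltriphenylphosphonium bromide C[P+](c1ccccc1)(c1ccccc1)c1ccccc1.[Br-]
Why: Wittig methylenation; the saturated ketone is the more electrophilic carbonyl (the enone is deactivated by conjugation), so one equivalent of ylide should react there only. The descriptor changes only because the priorities change; the quaternary centre is untouched.

Step 3
Reactants: 5 (4aS)-4a-methyl-5-methylidene-4,4a,5,6,7,8-hexahydronaphthalen-2(3H)-one
Product: 6 (4aS,5R)-4a,5-dimethyl-4,4a,5,6,7,8-hexahydronaphthalen-2(3H)-one (cis-dimethyl)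
Conditions: H2 (3 atm), RhCl(PPh3)3 (cat.), PhMe/EtOH, rt
Reagents that add atoms: none
Why: Homogeneous hydrogenation with RhCl(PPh3)3 takes a 1,1-disubstituted alkene much faster than a conjugated trisubstituted one. The angular methyl is axial on the neighbouring carbon and screens its face, so hydrogen should add anti to it and leave the new methyl cis to the angular methyl (C8, R).

Step 4
Reactants: 6 (4aS,5R)-4a,5-dimethyl-4,4a,5,6,7,8-hexahydronaphthalen-2(3H)-one
Product: 7 (4aS,5R)-1,8a-epoxy-4a,5-dimethyloctahydronaphthalen-2(1H)-one (epoxide epimers)
Conditions: 30% H2O2, NaOH, MeOH, 0 °C → rt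
Reagents that add atoms: hydrogen peroxide OO
Why: Weitz–Scheffer nucleophilic epoxidation of the enone. The epoxide configuration is irrelevant because both carbons lose their stereochemistry in step 5.

Step 5
Reactants: 7 (4aS,5R)-1,8a-epoxy-4a,5-dimethyloctahydronaphthalen-2(1H)-one; 8 4-methylbenzenesulfonohydrazide
Product: 10 (2S,3R)-2-(but-3-yn-1-yl)-2,3-dimethylcyclohexan-1-one, via tosylhydrazone 9 (not isolated)
Conditions: AcOH/CH2Cl2 (1:1), −20 °C → rt
Reagents that add atoms: none
Why: Eschenmoser–Tanabe fragmentation: the epoxy tosylhydrazone opens to a hydroxy azoalkene that fragments with loss of N2 and sulfinate, cutting C10–C14 to leave the C10 ketone and the terminal alkyne. C9 (quaternary) and C8 (β to the ketone) cannot epimerise.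

Step 6
Reactants: 10 (2S,3R)-2-(but-3-yn-1-yl)-2,3-dimethylcyclohexan-1-one
Product: 12 (2S,3R)-2,3-dimethyl-2-[4-(trimethylsilyl)but-3-yn-1-yl]cyclohexan-1-one, via silyl enol ether 11 (not isolated)
Conditions: LiN(iPr)2 (2.2 equiv), THF, −78 °C; Me3SiCl, −78 → 0 °C; then 1 M HCl, THF, 0 °C
Reagents that add atoms: chlorotrimethylsilane C[Si](C)(C)Cl
Why: Two equivalents of amide base give the enolate and the acetylide, both are silylated, and dilute acid then hydrolyses only the O-silyl enol ether. The C-silyl group masks the acidic alkyne C–H for the enolate steps 7 and 11 and for the nickel/chromium coupling.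

Step 7
Reactants: 12 (2S,3R)-2,3-dimethyl-2-[4-(trimethylsilyl)but-3-yn-1-yl]cyclohexan-1-one
Product: 13 (5R,6S)-5,6-dimethyl-6-[4-(trimethylsilyl)but-3-yn-1-yl]cyclohex-1-en-1-yl trifluoromethanesulfonate
Conditions: KN(SiMe3)2, THF, −78 °C; PhNTf2, −78 → 0 °C
Reagents that add atoms: N-phenylbis(trifluoromethanesulfonimide) O=S(=O)(N(c1ccccc1)S(=O)(=O)C(F)(F)F)C(F)(F)F
Why: Enolate O-triflation; C9 is quaternary, so only the C5 side can be enolised and the double bond of the triflate lies at C10=C5 without a regiochemical question.

Step 8
Reactants: 13 (5R,6S)-5,6-dimethyl-6-[4-(trimethylsilyl)but-3-yn-1-yl]cyclohex-1-en-1-yl trifluoromethanesulfonate; 3 methyl 2-methyl-5-oxopentanoate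
Product: 14 methyl 5-[(5R,6S)-5,6-dimethyl-6-(4-trimethylsilylbut-3-yn-1-yl)cyclohex-1-en-1-yl]-5-hydroxy-2-methylpentanoate (epimers at C2 and C5 of the chain)
Conditions: CrCl2 (4 equiv), NiCl2 (2 mol%), DMF, rt
Reagents that add atoms: none
Why: Nozaki–Hiyama–Kishi coupling: nickel inserts into the alkenyl triflate and passes the alkenyl group to chromium, whose alkenyl species adds to aldehydes only and leaves the ester alone. The C1 configuration of the adduct is erased in step 9.

Step 9
Reactants: 14 methyl 5-[(5R,6S)-5,6-dimethyl-6-(4-trimethylsilylbut-3-yn-1-yl)cyclohex-1-en-1-yl]-5-hydroxy-2-methylpentanoate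
Product: 15 methyl 5-[(5R,6S)-5,6-dimethyl-6-(4-trimethylsilylbut-3-yn-1-yl)cyclohex-1-en-1-yl]-2-methyl-5-oxopentanoate (C2 epimers)
Conditions: Dess–Martin periodinane, NaHCO3, CH2Cl2, 0 °C → rt
Reagents that add atoms: none
Why: Dess–Martin oxidation of the secondary allylic alcohol to the enone under buffered conditions that leave the silyl alkyne and the ester untouched.

Step 10
Reactants: 15 methyl 5-[(5R,6S)-5,6-dimethyl-6-(4-trimethylsilylbut-3-yn-1-yl)cyclohex-1-en-1-yl]-2-methyl-5-oxopentanoate
Product: 17 (6R)-6-[(5R,6S)-5,6-dimethyl-6-(4-trimethylsilylbut-3-yn-1-yl)cyclohex-1-en-1-yl]-3-methyloxan-2-one (C3 epimers), via hydroxy ester 16 (not isolated)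
Conditions: (S)-Me-CBS oxazaborolidine (0.2 equiv), catecholborane, PhMe, −78 °C; MeOH; then PPTS (cat.), PhMe, 60 °C
Reagents that add atoms: none
Why: Corey–Bakshi–Shibata reduction: the bulky cyclohexenyl group acts as the large and the CH2 chain as the small substituent, so the (S)-catalyst should give the (R)-carbinol at C1, and catecholborane at −78 °C reduces 1,2 without touching alkyne or alkene. Mild acid then closes the δ-lactone by acyl substitution, which does not involve the C1–O bond, so the configuration is retained.

Step 11
Reactants: 17 (6R)-6-[(5R,6S)-5,6-dimethyl-6-(4-trimethylsilylbut-3-yn-1-yl)cyclohex-1-en-1-yl]-3-methyloxan-2-one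
Product: 20 (1S,5S,6R,8aR)-1,5,6-trimethyl-5-[4-(trimethylsilyl)but-3-yn-1-yl]-1,2,3,5,6,7,8,8a-octahydronaphthalene-1-carboxylic acid, via silyl ketene acetal 18 (not isolated), via trimethylsilyl ester 19 (not isolated)
Conditions: LiN(iPr)2, Me3SiCl/Et3N, THF, −78 °C → rt; PhMe, 105 °C; then 1 M HCl, THF, rt
Reagents that add atoms: none
Why: Deprotonation at C4 (both C4 epimers of 17 give the same enolate) and O-silylation give the cyclic silyl ketene acetal 18, whose double-bond geometry is fixed by the ring; on heating it undergoes a concerted suprafacial [3,3] shift in which O–C1 breaks, C4–C5 forms and the double bond moves to C1=C10, and hydrolysis of silyl ester 19 frees acid 20. The closest known reaction type is the Ireland–Claisen rearrangement of lactone silyl ketene acetals, used for ring contraction of alkenyl lactones to cycloalkenecarboxylic acids. Ring A is closed not by a polar exo or endo cyclisation but by ring contraction: the six-membered lactone is exchanged for the six-membered carbocycle as the new σ bond forms inside a bicyclo[2.2.2]octane-like array with the bridges O–C(O), C2–C3 and C10–C5, so the pericyclic array can only be a boat. C5 is controlled by the C1 carbinol centre: the new bond enters the face of C5 from which the C1–O bond departs, and since C2 must lie syn to C5 the (1R) carbinol gives (5R). C4 is controlled by the ring-fixed enol ether geometry together with the boat: the carbon that was bridged to oxygen becomes the carboxyl group cis to C6 and the methyl ends up cis to H5, which is (4S). The step needs O- over C-silylation, favoured by the fully substituted enolate carbon and the amine-buffered chlorosilane, and attack at one face of C5 only, which is secured because the other face would require a trans double bond in ring A. The reactive rotamer places the small H1, not C2, beside the quaternary C9, so the crowding of ring B should not disfavour it. The silyl alkyne and the stereocentres C8 and C9 are spectators.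

Step 12
Reactants: 20 (1S,5S,6R,8aR)-1,5,6-trimethyl-5-[4-(trimethylsilyl)but-3-yn-1-yl]-1,2,3,5,6,7,8,8a-octahydronaphthalene-1-carboxylic acid
Product: 22 methyl (1S,5S,6R,8aR)-5-(but-3-yn-1-yl)-1,5,6-trimethyl-1,2,3,5,6,7,8,8a-octahydronaphthalene-1-carboxylate, via silylated methyl ester 21 (not isolated)
Conditions: MeI, K2CO3, DMF, rt; then MeOH, rt
Reagents that add atoms: iodomethane CI
Why: The hindered acid is esterified by SN2 O-alkylation of its carboxylate, which avoids acyl substitution at the neopentyl-like carbonyl. Methanol with the same carbonate base then removes the alkynyl silyl group; no stereocentre bears an acidic hydrogen.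

Step 13
Reactants: 22 methyl (1S,5S,6R,8aR)-5-(but-3-yn-1-yl)-1,5,6-trimethyl-1,2,3,5,6,7,8,8a-octahydronaphthalene-1-carboxylate
Product: 24 methyl (1S,5S,6R,8aR)-5-[(3E)-5-hydroxy-3-methylpent-3-en-1-yl]-1,5,6-trimethyl-1,2,3,5,6,7,8,8a-octahydronaphthalene-1-carboxylate, via alkenylalane 23 (not isolated)
Conditions: AlMe3 (3 equiv), Cp2ZrCl2 (0.25 equiv), CH2Cl2, 0 °C → rt; then (CH2O)n, THF, 0 °C → rt; aq. Rochelle salt
Reagents that add atoms: trimethylaluminium C[Al](C)C; formaldehyde (as paraformaldehyde) C=O
Why: Zirconium-catalysed methylalumination (Negishi carboalumination) adds methyl and aluminium syn across the terminal alkyne with methyl on the inner carbon, and the alkenyl–aluminium bond adds to formaldehyde with retention, so methyl and CH2OH end up cis (E alkene). The trisubstituted ring alkene is inert and the α-quaternary ester should be too hindered to be attacked at these temperatures.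

Step 14
Reactants: 24 methyl (1S,5S,6R,8aR)-5-[(3E)-5-hydroxy-3-methylpent-3-en-1-yl]-1,5,6-trimethyl-1,2,3,5,6,7,8,8a-octahydronaphthalene-1-carboxylate
Product: 25 methyl (1S,5S,6R,8aR)-5-{2-[(2R,3R)-3-(hydroxymethyl)-2-methyloxiran-2-yl]ethyl}-1,5,6-trimethyl-1,2,3,5,6,7,8,8a-octahydronaphthalene-1-carboxylate (target)
Conditions: Ti(OiPr)4 (cat.), D-(−)-diethyl tartrate (cat.), t-BuOOH, 4 Å MS, CH2Cl2, −20 °C
Reagents that add atoms: tert-butyl hydroperoxide CC(C)(C)OO
Why: Sharpless asymmetric epoxidation: only the allylic alcohol binds titanium, so the ring alkene is spared. For an E allylic alcohol of the geraniol type the D-(−)-tartrate delivers oxygen to the face that gives the (13R,14R)-epoxide (the L-(+)-tartrate gives the 2S,3S series), and the distant ring stereocentres should not interfere.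

Compound list

1 | 3-methyloxan-2-one (racemic) | CC1CCCOC1=O | starting material
2 | methyl 5-hydroxy-2-methylpentanoate (racemic) | COC(=O)C(C)CCCO | intermediate
3 | methyl 2-methyl-5-oxopentanoate (racemic) | COC(=O)C(C)CCC=O | intermediate
4 | (R)-Wieland–Miescher ketone, (8aR)-8a-methyl-3,4,8,8a-tetrahydronaphthalene-1,6(2H,7H)-dione | C[C@@]12CCC(=O)C=C1CCCC2=O | starting material
5 | (4aS)-4a-methyl-5-methylidene-4,4a,5,6,7,8-hexahydronaphthalen-2(3H)-one | C[C@@]12CCC(=O)C=C1CCCC2=C | intermediate
6 | (4aS,5R)-4a,5-dimethyl-4,4a,5,6,7,8-hexahydronaphthalen-2(3H)-one | C[C@@]12CCC(=O)C=C1CCC[C@H]2C | intermediate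
7 | (4aS,5R)-1,8a-epoxy-4a,5-dimethyloctahydronaphthalen-2(1H)-one (epoxide epimers) | C[C@@]12CCC(=O)C3OC13CCC[C@H]2C | intermediate
8 | 4-methylbenzenesulfonohydrazide | Cc1ccc(cc1)S(=O)(=O)NN | starting material
9 | tosylhydrazone of 7 | C[C@@]12CCC(=NNS(=O)(=O)c3ccc(C)cc3)C4OC14CCC[C@H]2C | intermediate
10 | (2S,3R)-2-(but-3-yn-1-yl)-2,3-dimethylcyclohexan-1-one | O=C1CCC[C@@H](C)[C@]1(C)CCC#C | intermediate
11 | trimethylsilyl enol ether of 12 (C10=C5) | C[Si](C)(C)OC1=CCC[C@@H](C)[C@]1(C)CCC#C[Si](C)(C)C | intermediate
12 | (2S,3R)-2,3-dimethyl-2-[4-(trimethylsilyl)but-3-yn-1-yl]cyclohexan-1-one | O=C1CCC[C@@H](C)[C@]1(C)CCC#C[Si](C)(C)C | intermediate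
13 | (5R,6S)-5,6-dimethyl-6-[4-(trimethylsilyl)but-3-yn-1-yl]cyclohex-1-en-1-yl trifluoromethanesulfonate | FC(F)(F)S(=O)(=O)OC1=CCC[C@@H](C)[C@]1(C)CCC#C[Si](C)(C)C | intermediate
14 | methyl 5-[(5R,6S)-5,6-dimethyl-6-(4-trimethylsilylbut-3-yn-1-yl)cyclohex-1-en-1-yl]-5-hydroxy-2-methylpentanoate (epimers at C2 and C5) | COC(=O)C(C)CCC(O)C1=CCC[C@@H](C)[C@]1(C)CCC#C[Si](C)(C)C | intermediate
15 | methyl 5-[(5R,6S)-5,6-dimethyl-6-(4-trimethylsilylbut-3-yn-1-yl)cyclohex-1-en-1-yl]-2-methyl-5-oxopentanoate (C2 epimers) | COC(=O)C(C)CCC(=O)C1=CCC[C@@H](C)[C@]1(C)CCC#C[Si](C)(C)C | intermediate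
16 | methyl (5R)-5-[(5R,6S)-5,6-dimethyl-6-(4-trimethylsilylbut-3-yn-1-yl)cyclohex-1-en-1-yl]-5-hydroxy-2-methylpentanoate (C2 epimers) | COC(=O)C(C)CC[C@@H](O)C1=CCC[C@@H](C)[C@]1(C)CCC#C[Si](C)(C)C | intermediate
17 | (6R)-6-[(5R,6S)-5,6-dimethyl-6-(4-trimethylsilylbut-3-yn-1-yl)cyclohex-1-en-1-yl]-3-methyloxan-2-one (C3 epimers) | CC1CC[C@@H](OC1=O)C2=CCC[C@@H](C)[C@]2(C)CCC#C[Si](C)(C)C | intermediate
18 | (2R)-2-[(5R,6S)-5,6-dimethyl-6-(4-trimethylsilylbut-3-yn-1-yl)cyclohex-1-en-1-yl]-5-methyl-6-(trimethylsilyloxy)-3,4-dihydro-2H-pyran | CC1=C(O[Si](C)(C)C)O[C@H](CC1)C2=CCC[C@@H](C)[C@]2(C)CCC#C[Si](C)(C)C | intermediate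
19 | trimethylsilyl ester of 20 | C[Si](C)(C)OC(=O)[C@@]1(C)CCC=C2[C@H]1CC[C@@H](C)[C@]2(C)CCC#C[Si](C)(C)C | intermediate
20 | (1S,5S,6R,8aR)-1,5,6-trimethyl-5-[4-(trimethylsilyl)but-3-yn-1-yl]-1,2,3,5,6,7,8,8a-octahydronaphthalene-1-carboxylic acid | OC(=O)[C@@]1(C)CCC=C2[C@H]1CC[C@@H](C)[C@]2(C)CCC#C[Si](C)(C)C | intermediate
21 | methyl ester of 20 | COC(=O)[C@@]1(C)CCC=C2[C@H]1CC[C@@H](C)[C@]2(C)CCC#C[Si](C)(C)C | intermediate
22 | methyl (1S,5S,6R,8aR)-5-(but-3-yn-1-yl)-1,5,6-trimethyl-1,2,3,5,6,7,8,8a-octahydronaphthalene-1-carboxylate | COC(=O)[C@@]1(C)CCC=C2[C@H]1CC[C@@H](C)[C@]2(C)CCC#C | intermediate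
23 | (E)-alkenyl(dimethyl)alane from 22 (methyl on C13, aluminium on C14) | COC(=O)[C@@]1(C)CCC=C2[C@H]1CC[C@@H](C)[C@]2(C)CC/C(C)=C/[Al](C)C | intermediate
24 | methyl (1S,5S,6R,8aR)-5-[(3E)-5-hydroxy-3-methylpent-3-en-1-yl]-1,5,6-trimethyl-1,2,3,5,6,7,8,8a-octahydronaphthalene-1-carboxylate | COC(=O)[C@@]1(C)CCC=C2[C@H]1CC[C@@H](C)[C@]2(C)CC/C(C)=C/CO | intermediate
25 | methyl (1S,5S,6R,8aR)-5-{2-[(2R,3R)-3-(hydroxymethyl)-2-methyloxiran-2-yl]ethyl}-1,5,6-trimethyl-1,2,3,5,6,7,8,8a-octahydronaphthalene-1-carboxylate | COC(=O)[C@@]1(C)CCC=C2[C@H]1CC[C@@H](C)[C@]2(C)CC[C@@]1(C)O[C@@H]1CO | target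

Total step count: 14. Longest linear sequence: 13 steps (4 to 25, steps 2–14); step 1 supplies fragment 3.

Least certain steps

Step 11 (key step). Most likely failure: C-silylation or self-acylation of the lactone enolate before it is trapped, or a [3,3] shift that is slow because a quaternary carbon must bond to a ring carbon near the crowded C9, so that hydrolysis back to 17 or thermal elimination across C1–O takes over. Any (1S) material carried from step 10 would be transferred into the (4R,5S) series. Fallback: set out from 13. Stille coupling with tributyl(vinyl)stannane (Pd(PPh3)4, LiCl, THF, reflux) should give the diene (5R,6S)-1-ethenyl-5,6-dimethyl-6-[4-(trimethylsilyl)but-3-yn-1-yl]cyclohex-1-ene F1. A Diels–Alder reaction of F1 with methyl methacrylate A4 (EtAlCl2, CH2Cl2, −78 → 0 °C) would form C2–C3 and C4–C5 and lead to 21, where the route is rejoined before the methanol stage of step 12. Regio-, endo/exo and facial selectivity would then rest on the substrate alone, and isomers might have to be separated.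

Step 3. Most likely failure: poor facial selectivity if the rhodium complex can also approach syn to the angular methyl, or slow reaction at the alkene beside the quaternary carbon with onset of enone reduction. Fallback: set out from 5. Epoxidise first (H2O2, NaOH, MeOH; only the enone reacts) to the epoxy ketone (4aS)-1,8a-epoxy-4a-methyl-5-methylideneoctahydronaphthalen-2(1H)-one F2. Then reduce the exocyclic alkene by manganese hydride hydrogen-atom transfer (Mn(dpm)3 cat., PhSiH3, t-BuOOH, i-PrOH, rt). There a tertiary radical at C8 takes up hydrogen under stereoelectronic rather than catalyst-approach control, which should favour the equatorial methyl cis to the angular one, and no conjugated alkene is left to compete. The product is 7.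

Step 8. Most likely failure: slow insertion of nickel into the triflate flanked by the quaternary carbon, so that reduction of the triflate or consumption of the aldehyde competes; partial lactonisation of 14 on work-up would also withdraw material from step 9. Fallback: set out from 12. Condensation with 2,4,6-triisopropylbenzenesulfonohydrazide (MeOH, cat. HCl, rt) should give the hydrazone F3. A Shapiro reaction (n-BuLi 2.2 equiv, THF, −78 → 0 °C) should give the alkenyllithium F4, whose double bond can only lie at C10=C5. Addition of F4 to 3 at −78 °C returns to the route at 14.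

Step 10. Most likely failure: insufficient facial selectivity if the catalyst is mismatched with the intrinsic bias from C9 or if the twisted enone binds poorly, and partial 1,4-reduction.

Step 13. Most likely failure: incomplete capture of alkenylalane 23 by formaldehyde, which after work-up leaves the protonated alkene, and methyl transfer from aluminium to the ester on long reaction times. Fallback: set out from 22. The same methylalumination (water-accelerated variant at −20 °C) is quenched with I2 to give the (E)-alkenyl iodide F5. A Nozaki–Hiyama–Kishi coupling of F5 with paraformaldehyde (CrCl2, NiCl2 cat., DMF, rt) returns to the route at 24.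

Further compounds

F1 | step 11 | (5R,6S)-1-ethenyl-5,6-dimethyl-6-[4-(trimethylsilyl)but-3-yn-1-yl]cyclohex-1-ene | C=CC1=CCC[C@@H](C)[C@]1(C)CCC#C[Si](C)(C)C
F2 | step 3 | (4aS)-1,8a-epoxy-4a-methyl-5-methylideneoctahydronaphthalen-2(1H)-one (epoxide epimers) | C[C@@]12CCC(=O)C3OC13CCCC2=C
F3 | step 8 | 2,4,6-triisopropylbenzenesulfonylhydrazone of 12 | CC(C)c1cc(C(C)C)c(c(c1)C(C)C)S(=O)(=O)NN=C1CCC[C@@H](C)[C@]1(C)CCC#C[Si](C)(C)C
F4 | step 8 | [(5R,6S)-5,6-dimethyl-6-(4-trimethylsilylbut-3-yn-1-yl)cyclohex-1-en-1-yl]lithium | [Li]C1=CCC[C@@H](C)[C@]1(C)CCC#C[Si](C)(C)C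
F5 | step 13 | methyl (1S,5S,6R,8aR)-5-[(3E)-4-iodo-3-methylbut-3-en-1-yl]-1,5,6-trimethyl-1,2,3,5,6,7,8,8a-octahydronaphthalene-1-carboxylate | COC(=O)[C@@]1(C)CCC=C2[C@H]1CC[C@@H](C)[C@]2(C)CC/C(C)=C/I
A1 | alternative 1 | methyl (2S)-2,7-dimethyl-9-(2-methyl-1,3-dioxolan-2-yl)-2-[(1E,3Z)-penta-1,3-dien-1-yl]nona-5,6-dienoate (allene axis as encoded) | COC(=O)[C@@](C)(CCC=[C@]=C(C)CCC1(C)OCCO1)/C=C/C=C\C
A2 | alternative 1 | bicyclic ester with C1=C10 and C6=C7 double bonds and C13 dioxolane | COC(=O)[C@@]1(C)CCC=C2[C@H]1C=C[C@@H](C)[C@]2(C)CCC1(C)OCCO1
A3 | alternative 2 | (5R,6S)-1-ethenyl-5,6-dimethyl-6-(prop-2-en-1-yl)cyclohex-1-ene | C=CC1=CCC[C@@H](C)[C@]1(C)CC=C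
A4 | alternative 2 | methyl methacrylate | COC(=O)C(C)=C
A5 | alternative 2 | methyl (1S,5S,6R,8aR)-1,5,6-trimethyl-5-(prop-2-en-1-yl)-1,2,3,5,6,7,8,8a-octahydronaphthalene-1-carboxylate | COC(=O)[C@@]1(C)CCC=C2[C@H]1CC[C@@H](C)[C@]2(C)CC=C
A6 | alternative 3 | 2-methylcyclohex-2-en-1-one | CC1=CCCCC1=O
A7 | alternative 3 | allyl iodide | C=CCI
A8 | alternative 3 | (2S,3R)-2,3-dimethyl-2-(prop-2-en-1-yl)cyclohexan-1-one | O=C1CCC[C@@H](C)[C@]1(C)CC=C
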